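**Assumption:** the chain is read as 14 CH2 groups between the acetoxy-bearing carbon and the ring (C23H38O5), the stereocentre is (S), and 1-pentadecyne, (S)-propylene oxide and 4-phenyloxazole are taken as catalogue compounds.

**Retrosynthetic overview**
1. The anhydride is the oxidised form of a 3-alkyl-4-methylfuran: singlet-oxygen [4+2] across C2/C5, then lactol oxidation; all five ring atoms are already in the furan.
2. The furan ring (the only ring, formed once) comes from an oxazole–alkyne Diels–Alder/retro-Diels–Alder between 4-phenyloxazole and the 2-alkyne (S)-nonadec-17-yn-2-yl acetate, with loss of PhCN.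
3. The 2-alkyne comes from a terminal alkyne by one-pot C-methylation/O-acetylation; the terminal alkyne comes from an alkyne zipper on (S)-octadec-4-yn-2-ol.
4. (S)-Octadec-4-yn-2-ol comes from 1-pentadecyne and (S)-propylene oxide, which supplies the only stereocentre.

**Route**

Step 1
Reactants: 1 1-pentadecyne; 2 (S)-propylene oxide
Product: 4 (S)-octadec-4-yn-2-ol, via lithium pentadec-1-yn-1-ide 3 (not isolated)
Conditions: n-BuLi (1.0 equiv), THF, −78 → 0 °C; then 2 (1.5 equiv), HMPA (or DMPU), 0 °C → rt; H2O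
Reagents that add atoms: none
Why: SN2 opening of the terminal epoxide by the lithium acetylide at the unhindered CH2; the C–O bond at the stereocentre is not touched, so (S) is retained.

Step 2
Reactants: 4 (S)-octadec-4-yn-2-ol
Product: 5 (S)-octadec-17-yn-2-ol
Conditions: KH (4.5 equiv), H2N(CH2)3NH2 (KAPA), 0 °C → rt, 3 h; then ice/H2O
Reagents that add atoms: none
Why: Alkyne-zipper isomerisation, driven by irreversible formation of the terminal acetylide, walks the triple bond 13 positions to the chain end; the carbinol carbon is an alkoxide throughout and is not deprotonated, so it does not racemise.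

Step 3
Reactants: 5 (S)-octadec-17-yn-2-ol
Product: 8 (S)-nonadec-17-yn-2-yl acetate, via dilithio alkynolate 6 (not isolated), via lithium (S)-nonadec-17-yn-2-olate 7 (not isolated)
Conditions: n-BuLi (2.05 equiv), THF, −78 → 0 °C; MeI (1.2 equiv), 0 °C → rt; then Ac2O (2 equiv), DMAP (cat.), 0 °C → rt; H2O
Reagents that add atoms: iodomethane CI; acetic anhydride CC(=O)OC(C)=O
Why: Acetylide alkylation followed by O-acylation in one pot: in THF the acetylide carbon is far more nucleophilic toward MeI than the secondary lithium alkoxide, which is then acetylated by Ac2O with no bond to the stereocentre broken.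

Step 4
Reactants: 8 (S)-nonadec-17-yn-2-yl acetate; 9 4-phenyloxazole
Product: 12 (2S)-16-(4-methylfuran-3-yl)hexadecan-2-yl acetate, via 5-alkyl cycloadduct 10 (not isolated), via 6-alkyl cycloadduct 11 (not isolated)
Conditions: 9 (4 equiv), neat, Et3N (trace), sealed tube, 240 °C, 36 h
Reagents that add atoms: none
Why: Oxazole–alkyne Diels–Alder across C2/C5 of the oxazole followed by retro-Diels–Alder loss of benzonitrile (Kondrat'eva-type furan synthesis); both regioisomeric adducts collapse to the same 3,4-disubstituted furan, and the remote acetate stereocentre is unaffected.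

Step 5
Reactants: 12 (2S)-16-(4-methylfuran-3-yl)hexadecan-2-yl acetate
Product: 16 (2S)-16-(4-methyl-2,5-dioxo-2,5-dihydrofuran-3-yl)hexadecan-2-yl acetate, via furan endoperoxide 13 (not isolated), via 4-alkyl hydroxybutenolide 14 (not isolated), via 3-alkyl hydroxybutenolide 15 (not isolated)
Conditions: O2, hν (visible), TPP (cat.), CH2Cl2, −78 °C; iPr2NEt (1.5 equiv), −78 °C → rt; then Dess–Martin periodinane (2.5 equiv), rt; dilute HCl work-up
Reagents that add atoms: oxygen O=O
Why: Singlet-oxygen [4+2] cycloaddition to the furan, Kornblum–DeLaMare fragmentation of the endoperoxide to the two regioisomeric γ-hydroxybutenolides, and Dess–Martin lactol oxidation, which converges both on the dialkylmaleic anhydride; the acetate is inert to all three.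

**Compound list**
1 | 1-pentadecyne | C#CCCCCCCCCCCCCC | starting material
2 | (S)-propylene oxide [(2S)-2-methyloxirane] | C[C@H]1CO1 | starting material
3 | lithium pentadec-1-yn-1-ide | [Li]C#CCCCCCCCCCCCCC | intermediate
4 | (S)-octadec-4-yn-2-ol | C[C@H](O)CC#CCCCCCCCCCCCCC | intermediate
5 | (S)-octadec-17-yn-2-ol | C[C@H](O)CCCCCCCCCCCCCCC#C | intermediate
6 | lithium (2S)-18-lithiooctadec-17-yn-2-olate | C[C@H](O[Li])CCCCCCCCCCCCCCC#C[Li] | intermediate
7 | lithium (S)-nonadec-17-yn-2-olate | C[C@H](O[Li])CCCCCCCCCCCCCCC#CC | intermediate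
8 | (S)-nonadec-17-yn-2-yl acetate | CC(=O)O[C@@H](C)CCCCCCCCCCCCCCC#CC | intermediate
9 | 4-phenyloxazole | c1ccc(cc1)-c1cocn1 | starting material
10 | (2S)-16-(6-methyl-3-phenyl-7-oxa-2-azabicyclo[2.2.1]hepta-2,5-dien-5-yl)hexadecan-2-yl acetate (bridgehead epimers) | CC(=O)O[C@@H](C)CCCCCCCCCCCCCCC1=C(C)C2OC1C(c3ccccc3)=N2 | intermediate
11 | (2S)-16-(5-methyl-3-phenyl-7-oxa-2-azabicyclo[2.2.1]hepta-2,5-dien-6-yl)hexadecan-2-yl acetate (bridgehead epimers) | CC(=O)O[C@@H](C)CCCCCCCCCCCCCCC1=C(C)C2OC1N=C2c3ccccc3 | intermediate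
12 | (2S)-16-(4-methylfuran-3-yl)hexadecan-2-yl acetate | CC(=O)O[C@@H](C)CCCCCCCCCCCCCCc1cocc1C | intermediate
13 | (2S)-16-(6-methyl-2,3,7-trioxabicyclo[2.2.1]hept-5-en-5-yl)hexadecan-2-yl acetate (bridgehead epimers) | CC(=O)O[C@@H](C)CCCCCCCCCCCCCCC1=C(C)C2OOC1O2 | intermediate
14 | (2S)-16-(2-hydroxy-4-methyl-5-oxo-2,5-dihydrofuran-3-yl)hexadecan-2-yl acetate (lactol epimers) | CC(=O)O[C@@H](C)CCCCCCCCCCCCCCC1=C(C)C(=O)OC1O | intermediate
15 | (2S)-16-(5-hydroxy-4-methyl-2-oxo-2,5-dihydrofuran-3-yl)hexadecan-2-yl acetate (lactol epimers) | CC(=O)O[C@@H](C)CCCCCCCCCCCCCCC1=C(C)C(O)OC1=O | intermediate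
16 | (2S)-16-(4-methyl-2,5-dioxo-2,5-dihydrofuran-3-yl)hexadecan-2-yl acetate | CC(=O)O[C@@H](C)CCCCCCCCCCCCCCC1=C(C)C(=O)OC1=O | target

**Step count:** 5 steps in total; the longest linear sequence is 5 steps.

**Steps most likely to fail, with fallbacks**

Step 4 is the weakest point, because an unactivated dialkylalkyne is a poor dienophile for the oxazole and needs about 240 °C. The fallback sets out from 8 and comes back at 12, building the furan through a different cycloaddition. Ene–yne cross-metathesis of 8 with ethylene (Grubbs II, toluene, 80 °C) gives the diene (2S)-18-methyl-17-methylidenenonadec-18-en-2-yl acetate F1. Singlet-oxygen [4+2] addition (O2, hν, TPP, CH2Cl2, 0 °C) gives the endoperoxide (2S)-16-(5-methyl-3,6-dihydro-1,2-dioxin-4-yl)hexadecan-2-yl acetate F2. Et3N followed by catalytic TsOH (Kornblum–DeLaMare opening, then cyclodehydration) delivers furan 12.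

Step 5 is next: the one-pot photooxygenation/oxidation may stall at the hydroxybutenolides, or the amine may consume the periodinane. The fallback sets out from 12 and comes back at 16 without singlet oxygen. Clauson-Kaas oxidation (Br2, MeOH, Na2CO3, −40 °C) gives the bis-acetal (2S)-16-(2,5-dimethoxy-4-methyl-2,5-dihydrofuran-3-yl)hexadecan-2-yl acetate F3 as a cis/trans mixture. Jones reagent in acetone at 0 °C hydrolyses and oxidises it to anhydride 16.

Step 2 is third: a 13-position zipper may stop short and leave inseparable internal alkynes. The fallback sets out from 2 and comes back at 5, placing the terminal alkyne by C–C bond formation instead. Lithiated 1-(trimethylsilyl)propyne (n-BuLi, THF) is alkylated with excess 1,12-dibromododecane to give (15-bromopentadec-1-yn-1-yl)trimethylsilane F4. Magnesium in THF converts it into [15-(trimethylsilyl)pentadec-14-yn-1-yl]magnesium bromide F5. This opens epoxide 2 at CH2 under CuI catalysis (−30 °C) to give (S)-18-(trimethylsilyl)octadec-17-yn-2-ol F6. K2CO3 in MeOH removes the silyl group to give 5.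

**Further compounds**
F1 | step 4 | (2S)-18-methyl-17-methylidenenonadec-18-en-2-yl acetate | CC(=O)O[C@@H](C)CCCCCCCCCCCCCCC(=C)C(C)=C
F2 | step 4 | (2S)-16-(5-methyl-3,6-dihydro-1,2-dioxin-4-yl)hexadecan-2-yl acetate | CC(=O)O[C@@H](C)CCCCCCCCCCCCCCC1=C(C)COOC1
F3 | step 5 | (2S)-16-(2,5-dimethoxy-4-methyl-2,5-dihydrofuran-3-yl)hexadecan-2-yl acetate | CC(=O)O[C@@H](C)CCCCCCCCCCCCCCC1=C(C)C(OC)OC1OC
F4 | step 2 | (15-bromopentadec-1-yn-1-yl)trimethylsilane | C[Si](C)(C)C#CCCCCCCCCCCCCCBr
F5 | step 2 | [15-(trimethylsilyl)pentadec-14-yn-1-yl]magnesium bromide | C[Si](C)(C)C#CCCCCCCCCCCCCC[Mg]Br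
F6 | step 2 | (S)-18-(trimethylsilyl)octadec-17-yn-2-ol | C[C@H](O)CCCCCCCCCCCCCCC#C[Si](C)(C)C
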